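**Retrosynthetic overview**

1. The route rests on the substitution of rings B and C. Each is a benzene with oxygens on C1, C2 and C3, the allyl on C5 and hydrogens on C4 and C6 (ring B: C1–O–ring A, C2–O–ring C, C3–OMe; ring C: C1–O–ring B, C2–OH, C3–OMe).
2. This pattern maps onto an aryloxyalkyne carbon (C1), a boron-bearing alkyne carbon (C2, latent oxygen) and the four carbons of 3-allylcyclobut-2-en-1-one (C3–C6).
3. Key disconnection, used twice: vinylketene–alkyne benzannulation across C2–C3, C1–C6 and C3–C4, from an ArO–C≡C–Bpin ynol ether and the cyclobutenone. The C3 phenol is then methylated and the C2–B bond oxidised to the C2 oxygen.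
4. Each ynol ether comes from the phenol, trichloroethylene, n-BuLi and i-PrOBpin. The cyclobutenone comes from 3-ethoxycyclobut-2-en-1-one and allylmagnesium bromide.
5. Ring order: ring A is bought as eugenol, ring B is built in step 4, and ring C is built in step 9 on the ring B phenol by the same sequence.

Key step: step 4

Remark: the target has no stereocentre. The stereocentres of intermediates 9, 12 and 22 form as racemates and are destroyed in the same step. Bpin is the 4,4,5,5-tetramethyl-1,3,2-dioxaborolan-2-yl group and i-PrOBpin is 2-isopropoxy-4,4,5,5-tetramethyl-1,3,2-dioxaborolane. The vinylketene that cyclobutenone 10 gives on heating is the same transient species in steps 4 and 9; it is numbered once, as 11, at step 4, where it first forms.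

**Route**

Step 1
Reactants: 1 eugenol (4-allyl-2-methoxyphenol); 2 trichloroethylene
Product: 3 4-allyl-1-{[(E)-1,2-dichloroethenyl]oxy}-2-methoxybenzene
Conditions: K2CO3, DMF, 70 °C
Reagents that add atoms: none
Why: Carbonate-mediated loss of HCl from trichloroethylene gives dichloroacetylene, to which the phenoxide adds in anti fashion (the standard aryl dichlorovinyl ether synthesis), and K2CO3 at 70 °C is too weak a base to move the allyl double bond into conjugation.

Step 2
Reactants: 3 4-allyl-1-{[(E)-1,2-dichloroethenyl]oxy}-2-methoxybenzene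
Product: 6 2-[(4-allyl-2-methoxyphenoxy)ethynyl]-4,4,5,5-tetramethyl-1,3,2-dioxaborolane, via lithium aryloxyacetylide 4 (not isolated), via lithium isopropoxyborate 5 (not isolated)
Conditions: n-BuLi (2.1 equiv), THF, −78 → −40 °C; i-PrOBpin, −78 °C; HCl·Et2O (1.0 equiv), −78 °C → rt; filtration under Ar
Reagents that add atoms: 2-isopropoxy-4,4,5,5-tetramethyl-1,3,2-dioxaborolane, CC(C)OB1OC(C)(C)C(C)(C)O1
Why: Vinylic deprotonation, β-elimination of LiCl and Li–Cl exchange on the chloroalkyne give acetylide 4 (the dichlorovinyl ether route to ynol ethers), which is borylated by the usual acetylide–borate ester addition and anhydrous protonolysis of ate complex 5; at −78 °C n-BuLi should leave the ArCH2 and ring protons alone.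

Step 3
Reactants: 7 3-ethoxycyclobut-2-en-1-one; 8 allylmagnesium bromide
Product: 10 3-allylcyclobut-2-en-1-one, via 1-allyl-3-ethoxycyclobut-2-en-1-ol 9 (not isolated)
Conditions: Et2O, −78 °C; then 1 M aq HCl, 0 °C, short contact
Reagents that add atoms: none
Why: 1,2-Addition of the Grignard reagent to the vinylogous ester carbonyl, then acid-promoted ionisation and hydrolysis of the enol ether carbinol (Stork–Danheiser transposition, the standard entry to 3-substituted cyclobutenones), should give 10; the cold dilute acid is kept brief so that the skipped diene does not move into conjugation.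

Step 4
Reactants: 6 2-[(4-allyl-2-methoxyphenoxy)ethynyl]-4,4,5,5-tetramethyl-1,3,2-dioxaborolane; 10 3-allylcyclobut-2-en-1-one
Product: 15 5-allyl-3-(4-allyl-2-methoxyphenoxy)-2-(4,4,5,5-tetramethyl-1,3,2-dioxaborolan-2-yl)phenol, via vinylketene 11 (not isolated), via 4-vinylcyclobutenone adduct 12 (not isolated), via dienylketene 13 (not isolated), via cyclohexa-2,4-dienone 14 (not isolated)
Conditions: 6 (1.3 equiv), toluene (0.3 M), 80 °C then 110 °C, Ar, sealed tube
Reagents that add atoms: none
Why: Proposed new method: at 80 °C cyclobutenone 10 opens reversibly by a four-electron electrocyclic process to vinylketene 11, which is trapped by the ynol ether in a (2+2) cycloaddition that forms C2–C3 and C1–C6 of ring B and gives 4-vinylcyclobutenone 12; a second four-electron opening gives dienylketene 13, whose six-electron disrotatory electrocyclisation forms C3–C4 and closes ring B as dienone 14, which tautomerises to phenol 15. The closest known reaction type is the Danheiser benzannulation of cyclobutenones with alkoxy- and siloxyalkynes, together with benzannulations of alkynylboronates that deliver arylboronates; an alkyne carrying both an aryloxy and a boryl group has not been used in this way. Ring B is thus closed by 6π-electrocyclisation of the dienylketene isomer that has the vinyl group cis to the ketene, and no stereocentre remains because the only one formed (C4 of 12) is lost on ring opening. The step needs regioselectivity in the ketene–alkyne (2+2) and chemoselectivity for the alkyne over the terminal alkenes: the aryloxy oxygen polarises the triple bond so that the boron-bearing carbon, whose developing negative charge is also stabilised by the empty boron p orbital, attacks the ketene carbonyl carbon, and unactivated monosubstituted alkenes are poor ketenophiles at this temperature. The 3-allyl group of 10 ends on C5, and an aryl ynol ether has no β-hydrogen on its oxygen substituent, so the retro-ene loss of an alkene that limits alkyl ynol ethers on heating cannot occur.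

Step 5
Reactants: 15 5-allyl-3-(4-allyl-2-methoxyphenoxy)-2-(4,4,5,5-tetramethyl-1,3,2-dioxaborolan-2-yl)phenol
Product: 16 2-[4-allyl-2-(4-allyl-2-methoxyphenoxy)-6-methoxyphenyl]-4,4,5,5-tetramethyl-1,3,2-dioxaborolane
Conditions: MeI, K2CO3, DMF, rt
Reagents that add atoms: iodomethane, CI
Why: Williamson ether synthesis on the potassium phenoxide; the anhydrous carbonate medium avoids the aqueous base that would protodeboronate a 2,6-dioxygenated arylboronate, and the allyl groups are inert.

Step 6
Reactants: 16 2-[4-allyl-2-(4-allyl-2-methoxyphenoxy)-6-methoxyphenyl]-4,4,5,5-tetramethyl-1,3,2-dioxaborolane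
Product: 17 4-allyl-2-(4-allyl-2-methoxyphenoxy)-6-methoxyphenol
Conditions: 30% aq H2O2, NaOH, THF–H2O, 0 °C; then aq Na2S2O3, aq NH4Cl
Reagents that add atoms: hydrogen peroxide, OO
Why: Hydroperoxide adds to boron and the aryl group migrates from boron to oxygen (oxidation of an arylboronic ester to a phenol), while alkaline H2O2 at 0 °C does not epoxidise isolated terminal alkenes.

Step 7
Reactants: 17 4-allyl-2-(4-allyl-2-methoxyphenoxy)-6-methoxyphenol; 2 trichloroethylene
Product: 18 5-allyl-1-(4-allyl-2-methoxyphenoxy)-2-{[(E)-1,2-dichloroethenyl]oxy}-3-methoxybenzene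
Conditions: K2CO3, DMF, 70–80 °C
Reagents that add atoms: none
Why: Same phenoxide addition to dichloroacetylene formed in situ as in step 1; the electrophile is a small linear alkyne, so the two ortho substituents of 17 should slow the addition but not stop it.

Step 8
Reactants: 18 5-allyl-1-(4-allyl-2-methoxyphenoxy)-2-{[(E)-1,2-dichloroethenyl]oxy}-3-methoxybenzene
Product: 21 2-{[4-allyl-2-(4-allyl-2-methoxyphenoxy)-6-methoxyphenoxy]ethynyl}-4,4,5,5-tetramethyl-1,3,2-dioxaborolane, via lithium aryloxyacetylide 19 (not isolated), via lithium isopropoxyborate 20 (not isolated)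
Conditions: n-BuLi (2.1 equiv), THF, −78 → −40 °C; i-PrOBpin, −78 °C; HCl·Et2O (1.0 equiv), −78 °C → rt; filtration under Ar
Reagents that add atoms: 2-isopropoxy-4,4,5,5-tetramethyl-1,3,2-dioxaborolane, CC(C)OB1OC(C)(C)C(C)(C)O1
Why: Same elimination, Li–Cl exchange and acetylide borylation sequence as in step 2, with the diaryl ether and methoxy groups inert to n-BuLi at −78 °C.

Step 9
Reactants: 21 2-{[4-allyl-2-(4-allyl-2-methoxyphenoxy)-6-methoxyphenoxy]ethynyl}-4,4,5,5-tetramethyl-1,3,2-dioxaborolane; 10 3-allylcyclobut-2-en-1-one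
Product: 25 5-allyl-3-[4-allyl-2-(4-allyl-2-methoxyphenoxy)-6-methoxyphenoxy]-2-(4,4,5,5-tetramethyl-1,3,2-dioxaborolan-2-yl)phenol, via 4-vinylcyclobutenone adduct 22 (not isolated), via dienylketene 23 (not isolated), via cyclohexa-2,4-dienone 24 (not isolated)
Conditions: 21 (1.3 equiv), toluene (0.3 M), 80 °C then 110 °C, Ar, sealed tube
Reagents that add atoms: none
Why: Proposed new method: on heating, cyclobutenone 10 opens by the same four-electron process as in step 4 to the vinylketene listed as 11, which should add to the aryloxy-polarised boryl alkyne of 21 in a regioselective (2+2) cycloaddition to give 22, after which a second four-electron opening to 23, six-electron electrocyclisation to 24 and tautomerisation build ring C with boron on C2; the closest known reaction type is again the Danheiser benzannulation of cyclobutenones with alkoxy- and siloxyalkynes, and the bulkier aryloxy group sits two atoms away from the reacting triple bond.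

Step 10
Reactants: 25 5-allyl-3-[4-allyl-2-(4-allyl-2-methoxyphenoxy)-6-methoxyphenoxy]-2-(4,4,5,5-tetramethyl-1,3,2-dioxaborolan-2-yl)phenol
Product: 26 2-{4-allyl-2-[4-allyl-2-(4-allyl-2-methoxyphenoxy)-6-methoxyphenoxy]-6-methoxyphenyl}-4,4,5,5-tetramethyl-1,3,2-dioxaborolane
Conditions: MeI, K2CO3, DMF, rt
Reagents that add atoms: iodomethane, CI
Why: Williamson O-methylation of the phenoxide under the same anhydrous conditions as in step 5, which spare the C–B bond and the three allyl groups.

Step 11
Reactants: 26 2-{4-allyl-2-[4-allyl-2-(4-allyl-2-methoxyphenoxy)-6-methoxyphenoxy]-6-methoxyphenyl}-4,4,5,5-tetramethyl-1,3,2-dioxaborolane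
Product: 27 4-allyl-2-[4-allyl-2-(4-allyl-2-methoxyphenoxy)-6-methoxyphenoxy]-6-methoxyphenol (CNP0153774.0)
Conditions: 30% aq H2O2, NaOH, THF–H2O, 0 °C; then aq Na2S2O3, aq NH4Cl
Reagents that add atoms: hydrogen peroxide, OO
Why: Oxidation of the arylboronic ester to the phenol by boron-to-oxygen aryl migration, as in step 6, should turn the C2–B bond of ring C into the free C2 hydroxyl of the target without touching the alkenes.

**Compound list**

1 | eugenol (4-allyl-2-methoxyphenol) | C=CCc1ccc(O)c(OC)c1 | starting material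
2 | trichloroethylene | ClC=C(Cl)Cl | starting material
3 | 4-allyl-1-{[(E)-1,2-dichloroethenyl]oxy}-2-methoxybenzene | C=CCc1ccc(O/C(Cl)=C\Cl)c(OC)c1 | intermediate
4 | lithium (4-allyl-2-methoxyphenoxy)acetylide | C=CCc1ccc(OC#C[Li])c(OC)c1 | intermediate
5 | lithium [(4-allyl-2-methoxyphenoxy)ethynyl](isopropoxy)(pinacolato)borate | [Li+].C=CCc1ccc(OC#C[B-]2(OC(C)C)OC(C)(C)C(C)(C)O2)c(OC)c1 | intermediate
6 | 2-[(4-allyl-2-methoxyphenoxy)ethynyl]-4,4,5,5-tetramethyl-1,3,2-dioxaborolane | C=CCc1ccc(OC#CB2OC(C)(C)C(C)(C)O2)c(OC)c1 | intermediate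
7 | 3-ethoxycyclobut-2-en-1-one | CCOC1=CC(=O)C1 | starting material
8 | allylmagnesium bromide | C=CC[Mg]Br | starting material
9 | 1-allyl-3-ethoxycyclobut-2-en-1-ol (racemic) | C=CCC1(O)C=C(OCC)C1 | intermediate
10 | 3-allylcyclobut-2-en-1-one | C=CCC1=CC(=O)C1 | intermediate
11 | 3-methylidenehexa-1,5-dien-1-one (vinylketene) | O=C=CC(=C)CC=C | intermediate
12 | 3-(4-allyl-2-methoxyphenoxy)-4-(penta-1,4-dien-2-yl)-2-(4,4,5,5-tetramethyl-1,3,2-dioxaborolan-2-yl)cyclobut-2-en-1-one (racemic) | C=CCc1ccc(OC2=C(B3OC(C)(C)C(C)(C)O3)C(=O)C2C(=C)CC=C)c(OC)c1 | intermediate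
13 | (3E)-3-(4-allyl-2-methoxyphenoxy)-5-methylidene-2-(4,4,5,5-tetramethyl-1,3,2-dioxaborolan-2-yl)octa-1,3,7-trien-1-one (C2 and C5 cis across C3=C4) | O=C=C(B1OC(C)(C)C(C)(C)O1)/C(Oc1ccc(CC=C)cc1OC)=C\C(=C)CC=C | intermediate
14 | 5-allyl-3-(4-allyl-2-methoxyphenoxy)-2-(4,4,5,5-tetramethyl-1,3,2-dioxaborolan-2-yl)cyclohexa-2,4-dien-1-one | O=C1CC(CC=C)=CC(Oc2ccc(CC=C)cc2OC)=C1B3OC(C)(C)C(C)(C)O3 | intermediate
15 | 5-allyl-3-(4-allyl-2-methoxyphenoxy)-2-(4,4,5,5-tetramethyl-1,3,2-dioxaborolan-2-yl)phenol | C=CCc1ccc(Oc2cc(CC=C)cc(O)c2B3OC(C)(C)C(C)(C)O3)c(OC)c1 | intermediate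
16 | 2-[4-allyl-2-(4-allyl-2-methoxyphenoxy)-6-methoxyphenyl]-4,4,5,5-tetramethyl-1,3,2-dioxaborolane | C=CCc1ccc(Oc2cc(CC=C)cc(OC)c2B3OC(C)(C)C(C)(C)O3)c(OC)c1 | intermediate
17 | 4-allyl-2-(4-allyl-2-methoxyphenoxy)-6-methoxyphenol | C=CCc1ccc(Oc2cc(CC=C)cc(OC)c2O)c(OC)c1 | intermediate
18 | 5-allyl-1-(4-allyl-2-methoxyphenoxy)-2-{[(E)-1,2-dichloroethenyl]oxy}-3-methoxybenzene | C=CCc1ccc(Oc2cc(CC=C)cc(OC)c2O/C(Cl)=C\Cl)c(OC)c1 | intermediate
19 | lithium [4-allyl-2-(4-allyl-2-methoxyphenoxy)-6-methoxyphenoxy]acetylide | C=CCc1ccc(Oc2cc(CC=C)cc(OC)c2OC#C[Li])c(OC)c1 | intermediate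
20 | lithium {[4-allyl-2-(4-allyl-2-methoxyphenoxy)-6-methoxyphenoxy]ethynyl}(isopropoxy)(pinacolato)borate | [Li+].C=CCc1ccc(Oc2cc(CC=C)cc(OC)c2OC#C[B-]3(OC(C)C)OC(C)(C)C(C)(C)O3)c(OC)c1 | intermediate
21 | 2-{[4-allyl-2-(4-allyl-2-methoxyphenoxy)-6-methoxyphenoxy]ethynyl}-4,4,5,5-tetramethyl-1,3,2-dioxaborolane | C=CCc1ccc(Oc2cc(CC=C)cc(OC)c2OC#CB3OC(C)(C)C(C)(C)O3)c(OC)c1 | intermediate
22 | 3-[4-allyl-2-(4-allyl-2-methoxyphenoxy)-6-methoxyphenoxy]-4-(penta-1,4-dien-2-yl)-2-(4,4,5,5-tetramethyl-1,3,2-dioxaborolan-2-yl)cyclobut-2-en-1-one (racemic) | C=CCc1ccc(Oc2cc(CC=C)cc(OC)c2OC4=C(B3OC(C)(C)C(C)(C)O3)C(=O)C4C(=C)CC=C)c(OC)c1 | intermediate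
23 | (3E)-3-[4-allyl-2-(4-allyl-2-methoxyphenoxy)-6-methoxyphenoxy]-5-methylidene-2-(4,4,5,5-tetramethyl-1,3,2-dioxaborolan-2-yl)octa-1,3,7-trien-1-one (C2 and C5 cis across C3=C4) | O=C=C(B1OC(C)(C)C(C)(C)O1)/C(Oc1c(OC)cc(CC=C)cc1Oc1ccc(CC=C)cc1OC)=C\C(=C)CC=C | intermediate
24 | 5-allyl-3-[4-allyl-2-(4-allyl-2-methoxyphenoxy)-6-methoxyphenoxy]-2-(4,4,5,5-tetramethyl-1,3,2-dioxaborolan-2-yl)cyclohexa-2,4-dien-1-one | O=C1CC(CC=C)=CC(Oc2c(OC)cc(CC=C)cc2Oc2ccc(CC=C)cc2OC)=C1B3OC(C)(C)C(C)(C)O3 | intermediate
25 | 5-allyl-3-[4-allyl-2-(4-allyl-2-methoxyphenoxy)-6-methoxyphenoxy]-2-(4,4,5,5-tetramethyl-1,3,2-dioxaborolan-2-yl)phenol | C=CCc1ccc(Oc2cc(CC=C)cc(OC)c2Oc2cc(CC=C)cc(O)c2B3OC(C)(C)C(C)(C)O3)c(OC)c1 | intermediate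
26 | 2-{4-allyl-2-[4-allyl-2-(4-allyl-2-methoxyphenoxy)-6-methoxyphenoxy]-6-methoxyphenyl}-4,4,5,5-tetramethyl-1,3,2-dioxaborolane | C=CCc1ccc(Oc2cc(CC=C)cc(OC)c2Oc2cc(CC=C)cc(OC)c2B3OC(C)(C)C(C)(C)O3)c(OC)c1 | intermediate
27 | 4-allyl-2-[4-allyl-2-(4-allyl-2-methoxyphenoxy)-6-methoxyphenoxy]-6-methoxyphenol (CNP0153774.0) | C=CCc1ccc(Oc2cc(CC=C)cc(OC)c2Oc2cc(CC=C)cc(OC)c2O)c(OC)c1 | target

**Step count**

Total: 11 steps. Longest linear sequence: 10 steps (1, 2, 4, 5, 6, 7, 8, 9, 10, 11 from eugenol). Cyclobutenone 10 is made in one step (step 3) and used in steps 4 and 9.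

**Steps most likely to fail**

1. Step 4 (proposed new method). The boryl group withdraws electron density from the ynol ether, so the (2+2) capture of vinylketene 11 may be too slow. The ketene would then oligomerise or acylate the phenol already formed, and the C–B bond ortho to the new hydroxyl may be lost by protodeboronation on prolonged heating. Fallback by Ullmann diaryl ether synthesis, setting out from eugenol 1 and coming back at dimer phenol 17. Amine-catalysed ortho-bromination of 1 (NBS, cat. i-Pr2NH, CH2Cl2, 0 °C) should give 4-allyl-2-bromo-6-methoxyphenol F1. Protection (MOMCl, i-Pr2NEt, CH2Cl2) gives 5-allyl-1-bromo-3-methoxy-2-(methoxymethoxy)benzene F2. Copper-catalysed coupling of F2 with a second portion of 1 (CuI, N,N-dimethylglycine, Cs2CO3, dioxane, 100 °C) gives 4-allyl-1-[5-allyl-3-methoxy-2-(methoxymethoxy)phenoxy]-2-methoxybenzene F3. HCl in MeOH removes the acetal and delivers 17.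

2. Step 9 (proposed new method). The same slow ketene capture applies, now with a bulkier and more electron-rich aryloxy group, and a larger polyolefinic substrate is exposed longer to 110 °C. Fallback setting out from dimer phenol 17 and coming back at target 27. Copper-catalysed Ullmann coupling of the hindered phenol 17 with the bromide 5-allyl-1-bromo-3-methoxy-2-(methoxymethoxy)benzene F2 (made from 1 as above; CuI, N,N-dimethylglycine, Cs2CO3, dioxane, 110 °C) should give 5-allyl-1-(4-allyl-2-methoxyphenoxy)-2-[5-allyl-3-methoxy-2-(methoxymethoxy)phenoxy]-3-methoxybenzene F4. HCl in MeOH then frees the C2 hydroxyl of ring C to give 27.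

3. Step 2 (the same holds for step 8). Release of the alkynylboronate from ate complex 5 with HCl may be accompanied by addition of HCl or water across the electron-rich triple bond, or by loss of boron from the sp carbon on work-up. Fallback setting out from dichlorovinyl ether 3 (through acetylide 4) and coming back at boryl ynol ether 6 with no acid. Acetylide 4 is trapped with ClB(N-i-Pr2)2 in THF at −78 °C to give 1-[(4-allyl-2-methoxyphenoxy)ethynyl]-N,N,N',N'-tetraisopropylboranediamine F5 after filtration of LiCl. Amine–diol exchange with pinacol in Et2O at rt then gives 6.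

**Further compounds**

F1 | step 4 | 4-allyl-2-bromo-6-methoxyphenol | C=CCc1cc(Br)c(O)c(OC)c1
F2 | step 4 | 5-allyl-1-bromo-3-methoxy-2-(methoxymethoxy)benzene | C=CCc1cc(Br)c(OCOC)c(OC)c1
F3 | step 4 | 4-allyl-1-[5-allyl-3-methoxy-2-(methoxymethoxy)phenoxy]-2-methoxybenzene | C=CCc1ccc(Oc2cc(CC=C)cc(OC)c2OCOC)c(OC)c1
F4 | step 9 | 5-allyl-1-(4-allyl-2-methoxyphenoxy)-2-[5-allyl-3-methoxy-2-(methoxymethoxy)phenoxy]-3-methoxybenzene | C=CCc1ccc(Oc2cc(CC=C)cc(OC)c2Oc2cc(CC=C)cc(OC)c2OCOC)c(OC)c1
F5 | step 2 | 1-[(4-allyl-2-methoxyphenoxy)ethynyl]-N,N,N',N'-tetraisopropylboranediamine | C=CCc1ccc(OC#CB(N(C(C)C)C(C)C)N(C(C)C)C(C)C)c(OC)c1
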